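**Retrosynthetic overview**

1. Target 28, (5'S,6E,6'E)-4,5'-retro-β,β-carotene, comes from allylic alcohol 26 by acid-induced loss of water with retro shift: C4–OH leaves, H-6' is lost, every chain double bond moves by one position and both exocyclic olefins (C6=C7, C6'=C7') form together.
2. 26 comes from C40 ketone 25, assembled by two Wittig reactions (C11'=C12', then C11=C12) from ring-B C15 salt 20, C10 dial 21 and ring-A C15 salt 12.
3. Ring A (first ring, step 1): C1–C2 and C5–C6 are made in one Michael–Claisen annulation of methyl isobutyrate with ethyl vinyl ketone. The enabling feature is that the methyl-bearing C5 of ring A lies between two sp2 carbons, C4 and C6, and C6 adjoins the quaternary C1, so at the ketone oxidation level ring A is 2,4,4-trimethylcyclohexane-1,3-dione. C6=O then anchors the chain (step 4) and C4=O becomes the leaving group of the retro shift (step 14), so both oxygens are removed again.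
4. Ring B (second ring, step 7): cationic cyclisation of the enol acetate of (S)-citronellal; its stereocentre becomes C5' and stays outside every conjugated system until the last step.
5. C7–C11 come from (E)-3-methylpent-2-en-4-yn-1-ol and C7'–C11' from a C5 phosphonate; no protecting groups are used.

Key step: step 1

Assumption: carotenoid numbering is used (ring A = cyclohexene ring C1–C6, ring B = saturated ring C1'–C6'); the target SMILES is read as (5'S,6E,6'E) with an all-E chain. Compounds 1, 2, 7, 13, 16 (supplied E-rich) and 21 are taken as commercially available.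

**Step 1**
Reactants: 1 methyl isobutyrate; 2 pent-1-en-3-one (ethyl vinyl ketone)
Product: 5 2,4,4-trimethylcyclohexane-1,3-dione, via lithium ester enolate 3 (not isolated), via lithium enolate of the Michael adduct 4 (not isolated)
Conditions: LiN(i-Pr)2 (1.05 equiv, commercial solution), THF, −78 °C; add 2, −78 °C → rt, 16 h; 1 M HCl
Reagents that add atoms: none
Why: LiN(i-Pr)2 converts 1 into enolate 3, whose fully substituted α-carbon (future C1) adds in Michael fashion to the unsubstituted β-carbon of 2 (future C2) and creates the gem-dimethyl quaternary centre; on warming, enolate 4 equilibrates by proton transfer to its ethyl-side regioisomer, whose α-carbon (future C5) attacks the ester carbonyl (future C6) and expels methoxide. The closest known reaction type is the tandem Michael–Claisen (Dieckmann-type) annulation of ester enolates with alkyl vinyl ketones to cyclohexane-1,3-diones. Ring A closes in the 6-exo-trig mode (enolate carbon onto the ester carbonyl). No stereocentre needs control, because C5 of the dione is enolisable and becomes sp2 in step 4. The selectivities needed are 1,4- over 1,2-addition, C- over O-acylation and closure through C5 rather than C3: the hindered isobutyrate enolate favours conjugate addition, only the C5 enolate reaches the ester through a six-membered transition state (the C3 enolate would have to form a cyclobutanone), and deprotonation of the β-diketone by the released methoxide drives the sequence forward. In one operation the step should deliver all nine carbons of ring A with C4 and C6 differentiated as carbonyl groups.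

**Step 2**
Reactants: 5 2,4,4-trimethylcyclohexane-1,3-dione
Product: 6 3-(2-methylpropoxy)-2,6,6-trimethylcyclohex-2-en-1-one
Conditions: i-BuOH (3 equiv), TsOH·H2O (cat.), toluene, reflux, azeotropic removal of water
Reagents that add atoms: 2-methylpropan-1-ol, CC(C)CO
Why: Acid-catalysed enol ether (vinylogous ester) formation should occur at the less hindered carbonyl (C4), away from the gem-dimethyl group, leaving the neopentyl-type C6 carbonyl free, as in the regioselective enol etherification of 4,4-dialkylcyclohexane-1,3-diones.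

**Step 3**
Reactants: 7 (E)-3-methylpent-2-en-4-yn-1-ol
Product: 8 (2E,4E)-3-methyl-5-(tributylstannyl)penta-2,4-dien-1-ol
Conditions: Bu3SnH (1.1 equiv), PdCl2(PPh3)2 (2 mol %), THF, 0 °C → rt
Reagents that add atoms: tributyltin hydride, CCCC[SnH](CCCC)CCCC
Why: Palladium-catalysed syn-hydrostannation of the terminal alkyne of a conjugated enyne should place tin on the terminal carbon and give the (4E)-dienylstannane, with the existing (2E) olefin untouched.

**Step 4**
Reactants: 8 (2E,4E)-3-methyl-5-(tributylstannyl)penta-2,4-dien-1-ol; 6 3-(2-methylpropoxy)-2,6,6-trimethylcyclohex-2-en-1-one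
Product: 11 (2E,4E)-3-methyl-5-(2,6,6-trimethyl-3-oxocyclohex-1-en-1-yl)penta-2,4-dien-1-ol, via dilithiated dienol 9 (not isolated), via dilithium carbinolate adduct 10 (not isolated)
Conditions: n-BuLi (2.1 equiv), THF, −78 °C; add 6, −78 → 0 °C; then 1 M HCl, THF, 0 °C → rt
Reagents that add atoms: water, O
Why: O-deprotonation and tin–lithium exchange should give a configurationally stable (E,E)-dienyllithium that adds 1,2 to the only carbonyl of 6, and dilute acid then hydrolyses the enol ether with loss of water (Stork–Danheiser alkylative carbonyl transposition), unveiling the C4 ketone and the tetrasubstituted C5=C6 olefin.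

**Step 5**
Reactants: 11 (2E,4E)-3-methyl-5-(2,6,6-trimethyl-3-oxocyclohex-1-en-1-yl)penta-2,4-dien-1-ol
Product: 12 [(2E,4E)-3-methyl-5-(2,6,6-trimethyl-3-oxocyclohex-1-en-1-yl)penta-2,4-dien-1-yl]triphenylphosphonium bromide
Conditions: PPh3·HBr (1.05 equiv), MeOH, rt
Reagents that add atoms: triphenylphosphine hydrobromide, [Br-].[PH+](c1ccccc1)(c1ccccc1)c1ccccc1
Why: PPh3·HBr should convert the allylic alcohol through its allyl cation into the primary allylic phosphonium salt (standard C15 Wittig salt formation), while the hindered cross-conjugated ketone stays inert.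

**Step 6**
Reactants: 13 (S)-citronellal
Product: 14 (3S)-3,7-dimethylocta-1,6-dien-1-yl acetate (E/Z mixture)
Conditions: Ac2O, KOAc, Et3N, 120 °C
Reagents that add atoms: acetic anhydride, CC(=O)OC(C)=O
Why: Enol acetylation of an enolisable aldehyde; the C3 stereocentre is not α to the carbonyl and is not touched.

**Step 7**
Reactants: 14 (3S)-3,7-dimethylocta-1,6-dien-1-yl acetate
Product: 15 (1R,6S)-2,2,6-trimethylcyclohexane-1-carbaldehyde
Conditions: 85% H3PO4, toluene, 80 °C; aqueous work-up; then K2CO3, MeOH, rt (equilibration at C1)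
Reagents that add atoms: water, O
Why: Cationic olefin cyclisation: protonation of the trisubstituted olefin gives a tertiary cation that is captured by the enol acetate carbon in a chair-like six-membered transition state (free citronellal would instead undergo the carbonyl-ene reaction), and hydrolysis of the acetoxycarbenium ion releases the aldehyde; C6 keeps the S configuration of citronellal and the epimerisable C1 should settle trans (1R) on base equilibration.

**Step 8**
Reactants: 15 (1R,6S)-2,2,6-trimethylcyclohexane-1-carbaldehyde; 16 ethyl (E)-4-(diethoxyphosphoryl)-3-methylbut-2-enoate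
Product: 18 ethyl (2E,4E)-3-methyl-5-[(1S,6S)-2,2,6-trimethylcyclohexyl]penta-2,4-dienoate, via sodium phosphonate carbanion 17 (not isolated)
Conditions: NaH, THF, 0 °C; add 15, 0 °C → rt
Reagents that add atoms: none
Why: Vinylogous Horner–Wadsworth–Emmons olefination with the stabilised C5 phosphonate anion should give mainly the (2E,4E)-dienoate; the base can only equilibrate the α-centre of 15 (to the trans arrangement, whose descriptor becomes 1S by priority change) and cannot touch the future C5'.

**Step 9**
Reactants: 18 ethyl (2E,4E)-3-methyl-5-[(1S,6S)-2,2,6-trimethylcyclohexyl]penta-2,4-dienoate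
Product: 19 (2E,4E)-3-methyl-5-[(1S,6S)-2,2,6-trimethylcyclohexyl]penta-2,4-dien-1-ol
Conditions: i-Bu2AlH (2.2 equiv), CH2Cl2, −78 → 0 °C; aq. KNaC4H4O6 work-up
Reagents that add atoms: none
Why: 1,2-Reduction of a conjugated ester to the allylic alcohol by i-Bu2AlH at low temperature leaves the diene untouched.

**Step 10**
Reactants: 19 (2E,4E)-3-methyl-5-[(1S,6S)-2,2,6-trimethylcyclohexyl]penta-2,4-dien-1-ol
Product: 20 {(2E,4E)-3-methyl-5-[(1S,6S)-2,2,6-trimethylcyclohexyl]penta-2,4-dien-1-yl}triphenylphosphonium bromide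
Conditions: PPh3·HBr (1.05 equiv), MeOH, rt
Reagents that add atoms: triphenylphosphine hydrobromide, [Br-].[PH+](c1ccccc1)(c1ccccc1)c1ccccc1
Why: Same allylic alcohol to phosphonium salt conversion as in step 5, with attack of PPh3 at the primary terminus of the dienyl cation.

**Step 11**
Reactants: 20 ring-B C15 phosphonium bromide; 21 (2E,4E,6E)-2,7-dimethylocta-2,4,6-trienedial (3 equiv, excess recovered)
Product: 23 (2E,4E,6E,8E,10E,12E)-2,7,11-trimethyl-13-[(1S,6S)-2,2,6-trimethylcyclohexyl]trideca-2,4,6,8,10,12-hexaenal, via ring-B C15 ylide 22 (not isolated)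
Conditions: NaOMe (1.1 equiv), MeOH/CH2Cl2, 0 °C, slow addition of 20 to 21; then n-heptane, 90 °C (Z→E)
Reagents that add atoms: none
Why: Wittig olefination of the semi-stabilised allylic ylide with one aldehyde group of the symmetrical dial, kept in excess so that mono-condensation dominates, followed by thermal equilibration of the new C11'=C12' bond to E.

**Step 12**
Reactants: 12 ring-A C15 phosphonium bromide; 23 C25 aldehyde
Product: 25 (5'S,6'S)-5',6'-dihydro-β,β-caroten-4-one, via ring-A C15 ylide 24 (not isolated)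
Conditions: NaOMe (1.2 equiv), MeOH/CH2Cl2, rt; then n-heptane, 90 °C (Z→E)
Reagents that add atoms: none
Why: Second Wittig olefination of the C15 + C10 + C15 type used for carotenoids with 4-oxo end groups; the hindered enone carbonyl should not react with the ylide, and the new C11=C12 bond is equilibrated to E.

**Step 13**
Reactants: 25 (5'S,6'S)-5',6'-dihydro-β,β-caroten-4-one
Product: 26 (4RS,5'S,6'S)-5',6'-dihydro-β,β-caroten-4-ol
Conditions: NaBH4, THF/MeOH, 0 °C
Reagents that add atoms: none
Why: 1,2-Hydride reduction of the cross-conjugated ring ketone (the echinenone to isocryptoxanthin type of reduction); the new C4 stereocentre forms without control and is destroyed in step 14.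

**Step 14**
Reactants: 26 (4RS,5'S,6'S)-5',6'-dihydro-β,β-caroten-4-ol
Product: 28 (5'S,6E,6'E)-4,5'-retro-β,β-carotene (target), via polyenyl cation 27 (not isolated)
Conditions: dry HCl in CHCl3 (about 0.03 M), 0 °C → rt, 10 min, argon, dark; then aq. NaHCO3; crystallisation
Reagents that add atoms: none
Why: Acid-induced allylic dehydration with retro shift (the caroten-4-ol to retro-dehydrocarotene and retinol to anhydroretinol type): ionisation of the allylic C4–OH gives cation 27 delocalised from C4 to C7', loss of the C6' proton should give the fully conjugated undecaene with both exocyclic olefins in their less strained E arrangements (C8 syn to C1, C8' syn to C5'), and C5', which is not part of the π-system, keeps its S configuration.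

**Compound list**

1 | methyl isobutyrate (methyl 2-methylpropanoate) | COC(=O)C(C)C | starting material
2 | pent-1-en-3-one (ethyl vinyl ketone) | C=CC(=O)CC | starting material
3 | lithium 1-methoxy-2-methylprop-1-en-1-olate (ester enolate of 1, formed in the flask) | COC(O[Li])=C(C)C | intermediate
4 | methyl 5-(lithiooxy)-2,2-dimethylhept-4-enoate (enolate of the Michael adduct, formed in the flask, geometry undefined) | COC(=O)C(C)(C)CC=C(O[Li])CC | intermediate
5 | 2,4,4-trimethylcyclohexane-1,3-dione (racemic at C2, enolisable) | CC1C(=O)CCC(C)(C)C1=O | intermediate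
6 | 3-(2-methylpropoxy)-2,6,6-trimethylcyclohex-2-en-1-one | CC1=C(OCC(C)C)CCC(C)(C)C1=O | intermediate
7 | (E)-3-methylpent-2-en-4-yn-1-ol | C#C/C(C)=C/CO | starting material
8 | (2E,4E)-3-methyl-5-(tributylstannyl)penta-2,4-dien-1-ol | CCCC[Sn](CCCC)(CCCC)/C=C/C(C)=C/CO | intermediate
9 | (1E,3E)-1-lithio-5-(lithiooxy)-3-methylpenta-1,3-diene (formed in the flask) | [Li]/C=C/C(C)=C/CO[Li] | intermediate
10 | dilithium alkoxide of 1-[(1E,3E)-5-hydroxy-3-methylpenta-1,3-dien-1-yl]-3-(2-methylpropoxy)-2,6,6-trimethylcyclohex-2-en-1-ol (racemic at C1, formed in the flask) | CC1=C(OCC(C)C)CCC(C)(C)C1(O[Li])/C=C/C(C)=C/CO[Li] | intermediate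
11 | (2E,4E)-3-methyl-5-(2,6,6-trimethyl-3-oxocyclohex-1-en-1-yl)penta-2,4-dien-1-ol | CC1=C(/C=C/C(C)=C/CO)C(C)(C)CCC1=O | intermediate
12 | [(2E,4E)-3-methyl-5-(2,6,6-trimethyl-3-oxocyclohex-1-en-1-yl)penta-2,4-dien-1-yl]triphenylphosphonium bromide | CC1=C(/C=C/C(C)=C/C[P+](c2ccccc2)(c2ccccc2)c2ccccc2)C(C)(C)CCC1=O.[Br-] | intermediate
13 | (S)-citronellal, (3S)-3,7-dimethyloct-6-enal | O=CC[C@@H](C)CCC=C(C)C | starting material
14 | (3S)-3,7-dimethylocta-1,6-dien-1-yl acetate (E/Z mixture at the enol double bond) | CC(=O)OC=C[C@@H](C)CCC=C(C)C | intermediate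
15 | (1R,6S)-2,2,6-trimethylcyclohexane-1-carbaldehyde (trans) | O=C[C@@H]1[C@@H](C)CCCC1(C)C | intermediate
16 | ethyl (E)-4-(diethoxyphosphoryl)-3-methylbut-2-enoate | CCOC(=O)/C=C(C)/CP(=O)(OCC)OCC | starting material
17 | sodium salt of the carbanion of 16 (delocalised, formed in the flask) | CCOC(=O)C=C(C)[CH-]P(=O)(OCC)OCC.[Na+] | intermediate
18 | ethyl (2E,4E)-3-methyl-5-[(1S,6S)-2,2,6-trimethylcyclohexyl]penta-2,4-dienoate (trans ring substituents) | CCOC(=O)/C=C(C)/C=C/[C@@H]1[C@@H](C)CCCC1(C)C | intermediate
19 | (2E,4E)-3-methyl-5-[(1S,6S)-2,2,6-trimethylcyclohexyl]penta-2,4-dien-1-ol | OC/C=C(C)/C=C/[C@@H]1[C@@H](C)CCCC1(C)C | intermediate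
20 | {(2E,4E)-3-methyl-5-[(1S,6S)-2,2,6-trimethylcyclohexyl]penta-2,4-dien-1-yl}triphenylphosphonium bromide | [Br-].c1ccc(cc1)[P+](c1ccccc1)(c1ccccc1)C/C=C(C)/C=C/[C@@H]2[C@@H](C)CCCC2(C)C | intermediate
21 | (2E,4E,6E)-2,7-dimethylocta-2,4,6-trienedial | O=C/C(C)=C/C=C/C=C(C)/C=O | starting material
22 | ylide of 20, {(2E,4E)-3-methyl-5-[(1S,6S)-2,2,6-trimethylcyclohexyl]penta-2,4-dien-1-ylidene}triphenylphosphorane (formed in the flask) | [CH-]([P+](c1ccccc1)(c1ccccc1)c1ccccc1)/C=C(C)/C=C/[C@@H]2[C@@H](C)CCCC2(C)C | intermediate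
23 | (2E,4E,6E,8E,10E,12E)-2,7,11-trimethyl-13-[(1S,6S)-2,2,6-trimethylcyclohexyl]trideca-2,4,6,8,10,12-hexaenal | O=C/C(C)=C/C=C/C=C(C)/C=C/C=C(C)/C=C/[C@@H]1[C@@H](C)CCCC1(C)C | intermediate
24 | ylide of 12 (formed in the flask) | CC1=C(/C=C/C(C)=C/[CH-][P+](c2ccccc2)(c2ccccc2)c2ccccc2)C(C)(C)CCC1=O | intermediate
25 | (5'S,6'S)-5',6'-dihydro-β,β-caroten-4-one (all-E) | CC1=C(/C=C/C(C)=C/C=C/C(C)=C/C=C/C=C(C)/C=C/C=C(C)/C=C/[C@@H]2[C@@H](C)CCCC2(C)C)C(C)(C)CCC1=O | intermediate
26 | (4RS,5'S,6'S)-5',6'-dihydro-β,β-caroten-4-ol (both C4 epimers) | CC1=C(/C=C/C(C)=C/C=C/C(C)=C/C=C/C=C(C)/C=C/C=C(C)/C=C/[C@@H]2[C@@H](C)CCCC2(C)C)C(C)(C)CCC1O | intermediate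
27 | (5'S,6'S)-5',6'-dihydro-β,β-caroten-4-ylium chloride (cation delocalised from C4 to C7', formed in the flask) | CC1=C(/C=C/C(C)=C/C=C/C(C)=C/C=C/C=C(C)/C=C/C=C(C)/C=C/[C@@H]2[C@@H](C)CCCC2(C)C)C(C)(C)CC[CH+]1.[Cl-] | intermediate
28 | (5'S,6E,6'E)-4,5'-retro-β,β-carotene (CNP0257724.1) | CC1=CCCC(C)(C)\C1=C/C=C(C)/C=C/C=C(C)/C=C/C=C/C(C)=C/C=C/C(C)=C/C=C1\[C@@H](C)CCCC1(C)C | target

**Totals and risks**

Total step count: 14. Longest linear sequence: 9 steps (13 → 28 through steps 6–14); the ring-A branch is 7 steps (1 → 28 through steps 1, 2, 4, 5, 12, 13, 14).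

Steps most likely to fail, in order of risk:

1. Step 14. The delocalised cation may lose a proton at C3 (next to the leaving-group site) instead of at the hindered C6'. Acid may also re-protonate the product and move the double bonds further, which would erode the C5' stereocentre through a C5'=C6' isomer and scramble the 6/6' geometry. The fallback replaces the cationic retro shift by an anionic one; it sets out from 25 and returns at 28. Ketone 25 is treated with KOt-Bu in THF at 0 °C under argon, so that proton transfer equilibrates the enolates towards the fully conjugated potassium (5'S)-4,5'-retro-β,β-caroten-4-olate F1 (removal of H-6', the vinylogous counterpart of the base-induced deconjugation of β-ionone to retro-ionone). O-Sulfonylation with PhNTf2 should give (5'S,6E,6'E)-4,5'-retro-β,β-caroten-4-yl trifluoromethanesulfonate F2. Hydrogenolysis of the C4–O bond with Pd(OAc)2/PPh3 (reduced in the flask to zerovalent palladium), HCO2H and Et3N in DMF at 40 °C should then give 28.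

2. Step 4. Tin–lithium exchange may be incomplete in the presence of the lithium alkoxide, and the aggregated dianion may add slowly to the neopentyl-type carbonyl of 6. The fallback uses a smaller sp nucleophile and then adjusts the oxidation level; it sets out from 7 and 6 and returns at 11. Enynol 7 is doubly deprotonated with EtMgBr (2 equiv, THF) to the bis(bromomagnesium) acetylide alkoxide F3, which adds to 6. Acidic work-up as in step 4 should give (E)-3-methyl-5-(2,6,6-trimethyl-3-oxocyclohex-1-en-1-yl)pent-2-en-4-yn-1-ol F4. Semi-hydrogenation (H2, Pd/CaCO3 poisoned with Pb(OAc)2, quinoline) should give (2E,4Z)-3-methyl-5-(2,6,6-trimethyl-3-oxocyclohex-1-en-1-yl)penta-2,4-dien-1-ol F5, whose strained Z olefin is isomerised with catalytic I2 in daylight to 11.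

3. Step 11. The product aldehyde may be olefinated a second time (bis-adduct), and Z/E mixtures may form at the new double bond. The fallback uses an unsymmetrical C10 unit; it sets out from 20 and returns at 23. Ylide 22, generated from 20 as in step 11, is condensed with the known ethyl (2E,4E,6E)-2,7-dimethyl-8-oxoocta-2,4,6-trienoate (CCOC(=O)/C(C)=C/C=C/C=C(C)/C=O), which has only one aldehyde group. This should give ethyl (2E,4E,6E,8E,10E,12E)-2,7,11-trimethyl-13-[(1S,6S)-2,2,6-trimethylcyclohexyl]trideca-2,4,6,8,10,12-hexaenoate F6. Reduction with i-Bu2AlH (CH2Cl2, −78 °C) should give (2E,4E,6E,8E,10E,12E)-2,7,11-trimethyl-13-[(1S,6S)-2,2,6-trimethylcyclohexyl]trideca-2,4,6,8,10,12-hexaen-1-ol F7, and oxidation with MnO2 (CH2Cl2, rt) returns 23.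

**Further compounds**

F1 | step 14 | potassium (5'S)-4,5'-retro-β,β-caroten-4-olate | CC1=C(O[K])CCC(C)(C)\C1=C/C=C(C)/C=C/C=C(C)/C=C/C=C/C(C)=C/C=C/C(C)=C/C=C1\[C@@H](C)CCCC1(C)C
F2 | step 14 | (5'S,6E,6'E)-4,5'-retro-β,β-caroten-4-yl trifluoromethanesulfonate | CC1=C(OS(=O)(=O)C(F)(F)F)CCC(C)(C)\C1=C/C=C(C)/C=C/C=C(C)/C=C/C=C/C(C)=C/C=C/C(C)=C/C=C1\[C@@H](C)CCCC1(C)C
F3 | step 4 | bis(bromomagnesium) derivative of 7 (acetylide and alkoxide) | Br[Mg]C#C/C(C)=C/CO[Mg]Br
F4 | step 4 | (E)-3-methyl-5-(2,6,6-trimethyl-3-oxocyclohex-1-en-1-yl)pent-2-en-4-yn-1-ol | CC1=C(C#C/C(C)=C/CO)C(C)(C)CCC1=O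
F5 | step 4 | (2E,4Z)-3-methyl-5-(2,6,6-trimethyl-3-oxocyclohex-1-en-1-yl)penta-2,4-dien-1-ol | CC1=C(/C=C\C(C)=C\CO)C(C)(C)CCC1=O
F6 | step 11 | ethyl (2E,4E,6E,8E,10E,12E)-2,7,11-trimethyl-13-[(1S,6S)-2,2,6-trimethylcyclohexyl]trideca-2,4,6,8,10,12-hexaenoate | CCOC(=O)/C(C)=C/C=C/C=C(C)/C=C/C=C(C)/C=C/[C@@H]1[C@@H](C)CCCC1(C)C
F7 | step 11 | (2E,4E,6E,8E,10E,12E)-2,7,11-trimethyl-13-[(1S,6S)-2,2,6-trimethylcyclohexyl]trideca-2,4,6,8,10,12-hexaen-1-ol | OC/C(C)=C/C=C/C=C(C)/C=C/C=C(C)/C=C/[C@@H]1[C@@H](C)CCCC1(C)C
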